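The ring is traced back to benzoic acid. The cis diol at C4 and C5 of the cyclohexenone ring, with C5 quaternary and bonded to chain carbon C1', is the ipso,ortho cis-dihydrodiol that a benzoate dioxygenase installs on the arene; the carboxyl carbon is C1'. One whole-cell oxidation of commercial benzoic acid, which needs no prior chemical step, therefore forms both C–O bonds and both stereocentres and leaves a diene. The carboxyl group then serves twice: as a tether it delivers oxygen to C1 by iodolactonisation, which differentiates the two ring alkenes, and after reduction to a neopentyl triflate it accepts a (Z)-hexadec-7-enyl copper reagent to complete the C17 chain.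

Key step: step 1

Remark (numbering): in every compound the ring atoms carry the numbers of the target: C1 is the future ketone carbon, C2=C3 the retained alkene, C4 the secondary carbinol, C5 the quaternary carbinol, C6 the future CH2; C1' is the carboxyl-derived carbon on C5.

Remark (assumption): the benzoate-dioxygenase-positive, cis-diol-dehydrogenase-negative strain Ralstonia eutropha B9 is taken from a culture collection and counts as the catalyst of step 1, not as a starting material.

Step 1
Reactants: 1 benzoic acid
Product: 2 (1S,2R)-1,2-dihydroxycyclohexa-3,5-diene-1-carboxylic acid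
Conditions: R. eutropha B9 (growing whole cells), benzoate fed in portions, fructose, mineral salts medium pH 7, air, 30 °C; cells removed, pH 3 at 0 °C, EtOAc
Reagents that add atoms: dioxygen O=O
Why: Benzoate 1,2-dioxygenase, a Rieske non-heme iron enzyme supplied with electrons from cellular NADH, activates O2 at its mononuclear iron and passes both oxygen atoms to one face of the ipso and ortho carbons (C5 and C4), so the arene is dearomatised to a cis-dihydrodiol; the closest known reaction type is the classical microbial cis-dihydroxylation of arenes. No ring is closed. Both new stereocentres are under catalyst control: the cis relation follows from suprafacial delivery of a single O2 molecule, and the absolute (1S,2R) sense from the way the carboxylate is anchored in the active site. The step needs ipso,ortho regioselectivity, which the same carboxylate binding secures, and survival of the diol, which the missing dihydrodiol dehydrogenase of the mutant secures, since the wild type would decarboxylate it to catechol. Benzoic acid carries no other group that could interfere.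

Step 2
Reactants: 2 (1S,2R)-1,2-dihydroxycyclohexa-3,5-diene-1-carboxylic acid
Product: 3 (3aS,7aR)-2,2-dimethyl-3a,7a-dihydro-1,3-benzodioxole-3a-carboxylic acid (cis-fused C4/C5 acetonide of 2)
Conditions: Me2C(OMe)2, TsOH·H2O (cat.), acetone, 0 °C → rt; Et3N quench
Reagents that add atoms: 2,2-dimethoxypropane COC(C)(C)OC
Why: Acid-catalysed transketalisation closes the dioxolane on the cis-1,2-diol without touching either stereocentre, and low acid loading with a basic quench should prevent dehydrative aromatisation.

Step 3
Reactants: 3 acetonide acid
Product: 4 iodo-γ-lactone (carboxyl oxygen bonded to C1 on the carboxyl face, iodine on C6 on the opposite face, C2=C3 intact, C4/C5 acetonide)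
Conditions: I2, NaHCO3, MeCN, 0 °C, dark
Reagents that add atoms: iodine II
Why: Iodolactonisation: iodonium ions form reversibly on both alkenes, but only the one across C1=C6 on the face opposite the carboxylate can be captured intramolecularly, and it should open at C1 because that carbon is allylic and closure there gives the five-membered lactone of a 6-oxabicyclo[3.2.1]octene, so the tether sets the C1–O bond cis to the carboxyl carbon and iodine ends up anti on C6 (both centres are erased later, in steps 4 and 13).

Step 4
Reactants: 4 iodo-γ-lactone
Product: 5 γ-lactone (as 4, with C6 as CH2)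
Conditions: Bu3SnH, AIBN (cat.), PhH, 80 °C
Reagents that add atoms: none
Why: Radical chain dehalogenation: the stannyl radical abstracts iodine and the secondary, non-allylic C6 radical is quenched by tin hydride faster than it can fragment or rearrange, which leaves the lactone, the acetonide and the C2=C3 alkene untouched.

Step 5
Reactants: 5 γ-lactone
Product: 6 methyl (3aS,5S,7aR)-5-hydroxy-2,2-dimethyl-3a,4,5,7a-tetrahydro-1,3-benzodioxole-3a-carboxylate (C1–OH cis to the ester)
Conditions: K2CO3 (cat.), MeOH, 0 °C → rt
Reagents that add atoms: methanol CO
Why: Base-catalysed transesterification opens the strained bridged lactone at the acyl carbon, which frees the C1 hydroxyl with retention and cannot epimerise C5 because that carbon bears no hydrogen.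

Step 6
Reactants: 6 hydroxy ester
Product: 7 C1 O-tert-butyldiphenylsilyl ether of 6
Conditions: TBDPSCl, imidazole, DMAP (cat.), DMF, rt
Reagents that add atoms: tert-butyl(chloro)diphenylsilane CC(C)(C)[Si](Cl)(c1ccccc1)c1ccccc1
Why: Silylation of the only free hydroxyl; the bulky, weakly nucleophilic TBDPS ether is chosen so that it neither migrates to the C1' oxygen after step 7 nor displaces the triflate made in step 10.

Step 7
Reactants: 7 silyl ether ester
Product: 8 primary alcohol (C5–CH2OH, C1–OTBDPS, C4/C5 acetonide, C2=C3)
Conditions: LiAlH4, THF, 0 °C
Reagents that add atoms: none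
Why: Hydride reduction of the ester gives the neopentyl alcohol, with the silyl ether, acetonide and alkene inert to LiAlH4 at 0 °C.

Step 8
Reactants: 9 7-bromoheptan-1-ol
Product: 10 7-bromoheptanal
Conditions: TEMPO (cat.), PhI(OAc)2, CH2Cl2, rt
Reagents that add atoms: none
Why: Oxoammonium (TEMPO) oxidation of a primary alcohol stops at the aldehyde and does not touch the primary bromide.

Step 9
Reactants: 10 7-bromoheptanal; 11 nonyltriphenylphosphonium bromide
Product: 13 (Z)-1-bromohexadec-7-ene, via nonylidenetriphenylphosphorane 12 (not isolated)
Conditions: 11, NaHMDS, THF, 0 °C; then 10, −78 °C → rt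
Reagents that add atoms: none
Why: Wittig olefination with a non-stabilised ylide under lithium-free conditions closes the cis-oxaphosphetane kinetically and should therefore give the Z-alkene, the aldehyde reacting far faster than the alkyl bromide at low temperature.

Step 10
Reactants: 8 primary alcohol
Product: 14 C1' triflate of 8
Conditions: Tf2O, 2,6-lutidine, CH2Cl2, −78 °C; cold work-up, used at once
Reagents that add atoms: triflic anhydride O=S(=O)(OS(=O)(=O)C(F)(F)F)C(F)(F)F
Why: Sulfonylation of the primary alcohol with a hindered base; the neopentyl triflate cannot eliminate because C5 carries no hydrogen and it solvolyses slowly, so it should survive a cold work-up.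

Step 11
Reactants: 14 C1' triflate; 13 (Z)-1-bromohexadec-7-ene
Product: 16 coupled silyl ether acetonide bearing the (Z)-heptadec-8-enyl chain on C5, via (Z)-hexadec-7-enylmagnesium bromide 15 (not isolated)
Conditions: 13, Mg, THF, 40 °C; then CuBr·SMe2 (10 mol %), 14, Et2O/THF, −40 → 0 °C
Reagents that add atoms: none
Why: Copper-catalysed sp3–sp3 cross-coupling of a Grignard reagent with a primary alkyl triflate: the transient alkylcuprate displaces triflate at C1' by SN2, the remote C7 alkene of the Grignard reagent keeps its geometry, and the silyl ether, acetonide and ring alkene are inert to the reagent below 0 °C.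

Step 12
Reactants: 16 coupled silyl ether acetonide
Product: 17 allylic alcohol (16 without the silyl group, C1–OH free)
Conditions: TBAF, THF, rt
Reagents that add atoms: none
Why: Fluoride-driven desilylation, paid for by the strong Si–F bond, frees the C1 alcohol without affecting the acetonide or either alkene.

Step 13
Reactants: 17 allylic alcohol
Product: 18 enone acetonide (4,5-O-isopropylidene derivative of the target)
Conditions: Dess–Martin periodinane, NaHCO3, CH2Cl2, 0 °C → rt
Reagents that add atoms: none
Why: Dess–Martin oxidation converts the only free hydroxyl, an allylic secondary alcohol, into the conjugated C1 ketone under buffered, near-neutral conditions, which avoids β-elimination of the C5 oxygen and leaves the Z-alkene alone.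

Step 14
Reactants: 18 enone acetonide
Product: 19 (4R,5S)-4,5-dihydroxy-5-[(Z)-heptadec-8-enyl]cyclohex-2-en-1-one
Conditions: 1 M aq. HCl, THF, rt
Reagents that add atoms: none
Why: Acid-catalysed acetal hydrolysis cleaves only the O–CMe2 bonds, so C4 and C5 keep the configuration set by the enzyme, and dilute acid at room temperature should be too mild to dehydrate the β-hydroxy ketone.

Compound list

1 | benzoic acid | OC(=O)c1ccccc1 | starting material
2 | (1S,2R)-1,2-dihydroxycyclohexa-3,5-diene-1-carboxylic acid | OC(=O)[C@]1(O)C=CC=C[C@H]1O | intermediate
3 | (3aS,7aR)-2,2-dimethyl-3a,7a-dihydro-1,3-benzodioxole-3a-carboxylic acid | OC(=O)[C@]12C=CC=C[C@H]1OC(C)(C)O2 | intermediate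
4 | iodo-γ-lactone (lactone O on C1 cis to the carboxyl carbon, I on C6 trans to it, C2=C3, C4/C5 acetonide) | O=C1O[C@@H]2C=C[C@H]3OC(C)(C)O[C@]13[C@H]2I | intermediate
5 | γ-lactone (4 with C6 as CH2) | O=C1O[C@@H]2C=C[C@H]3OC(C)(C)O[C@]13C2 | intermediate
6 | methyl (3aS,5S,7aR)-5-hydroxy-2,2-dimethyl-3a,4,5,7a-tetrahydro-1,3-benzodioxole-3a-carboxylate | COC(=O)[C@]12C[C@H](O)C=C[C@H]1OC(C)(C)O2 | intermediate
7 | C1 O-TBDPS ether of 6 | COC(=O)[C@]12C[C@H](O[Si](c3ccccc3)(c3ccccc3)C(C)(C)C)C=C[C@H]1OC(C)(C)O2 | intermediate
8 | primary alcohol (C5–CH2OH, C1–OTBDPS, C4/C5 acetonide) | OC[C@]12C[C@H](O[Si](c3ccccc3)(c3ccccc3)C(C)(C)C)C=C[C@H]1OC(C)(C)O2 | intermediate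
9 | 7-bromoheptan-1-ol | OCCCCCCCBr | starting material
10 | 7-bromoheptanal | O=CCCCCCCBr | intermediate
11 | nonyltriphenylphosphonium bromide | CCCCCCCCC[P+](c1ccccc1)(c1ccccc1)c1ccccc1.[Br-] | starting material
12 | nonylidenetriphenylphosphorane | CCCCCCCCC=P(c1ccccc1)(c1ccccc1)c1ccccc1 | intermediate (not isolated)
13 | (Z)-1-bromohexadec-7-ene | CCCCCCCC/C=C\CCCCCCBr | intermediate
14 | C1' triflate of 8 | O=S(=O)(OC[C@]12C[C@H](O[Si](c3ccccc3)(c3ccccc3)C(C)(C)C)C=C[C@H]1OC(C)(C)O2)C(F)(F)F | intermediate
15 | (Z)-hexadec-7-enylmagnesium bromide | CCCCCCCC/C=C\CCCCCC[Mg]Br | intermediate (not isolated)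
16 | coupled silyl ether acetonide (C5 (Z)-heptadec-8-enyl, C1–OTBDPS, C4/C5 acetonide) | CCCCCCCC/C=C\CCCCCCC[C@]12C[C@H](O[Si](c3ccccc3)(c3ccccc3)C(C)(C)C)C=C[C@H]1OC(C)(C)O2 | intermediate
17 | allylic alcohol (C1–OH cis to the chain, C4/C5 acetonide) | CCCCCCCC/C=C\CCCCCCC[C@]12C[C@H](O)C=C[C@H]1OC(C)(C)O2 | intermediate
18 | enone acetonide (4,5-O-isopropylidene derivative of the target) | CCCCCCCC/C=C\CCCCCCC[C@]12CC(=O)C=C[C@H]1OC(C)(C)O2 | intermediate
19 | (4R,5S)-4,5-dihydroxy-5-[(Z)-heptadec-8-enyl]cyclohex-2-en-1-one | CCCCCCCC/C=C\CCCCCCC[C@]1(O)CC(=O)C=C[C@H]1O | target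

Total step count: 14. Longest linear sequence: 12 (steps 1–7 and 10–14). Steps 8 and 9 prepare the side chain, which enters at step 11.

Steps most likely to fail

Step 3 (iodolactonisation). The danger is loss of site control. Iodine may engage the more electron-rich C2=C3 alkene instead of C1=C6. The carboxylate may also close in a 4-exo mode at C6 or in a 1,4 mode at C3 instead of at C1. The fallback sets out from 3 and returns at 5. Mercury(II) acetate in acetonitrile, followed by exchange of acetate for chloride with brine, should give the chloromercurio γ-lactone F1. Oxymercuration is reversible, so the closure is under thermodynamic control and should settle on the five-membered lactone at the allylic carbon C1. Radical demercuration with Bu3SnH and AIBN then gives 5 directly.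

Step 11 (coupling at C1'). Displacement at the neopentyl carbon may be slow. Attack of the organometallic at sulfur (returning 8), halide exchange, or intramolecular displacement by the C1 silyl ether oxygen could then compete. The fallback sets out from 8 and returns at 16. It forms the C1'–C2' bond by carbonyl addition instead of substitution. Dess–Martin oxidation of 8 should give the aldehyde F2. Addition of the Grignard reagent 15 in THF at −78 °C gives the C1' carbinol F3 as a mixture of epimers, which is of no consequence. Deprotonation with NaH and treatment with CS2 and MeI gives the S-methyl xanthate F4. Barton–McCombie deoxygenation (Bu3SnH, Et3B/air, rt, to spare the Z-alkene) then gives 16.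

Step 14 (acetonide removal on the β-hydroxy enone). Acid may trigger β-elimination of the tertiary C5 hydroxyl, followed by loss of the C4 hydroxyl and aromatisation to a phenol. The fallback sets out from 17 and returns at 19. It moves the acidic step to a stage where no ketone is present. Aqueous acetic acid on 17 should give the triol F5. Phenylboronic acid in toluene with MgSO4 masks only the cis C4/C5 diol as the cyclic phenylboronate F6, because the C1 hydroxyl is trans to both. Dess–Martin oxidation of the remaining C1 hydroxyl gives the enone boronate F7. Neutral transesterification with excess pinacol in THF at room temperature then releases 19.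

Further compounds

F1 | step 3 | chloromercurio γ-lactone (HgCl on C6 in place of the iodine of 4) | O=C1O[C@@H]2C=C[C@H]3OC(C)(C)O[C@]13[C@H]2[Hg]Cl
F2 | step 11 | C1' aldehyde from 8 | O=C[C@]12C[C@H](O[Si](c3ccccc3)(c3ccccc3)C(C)(C)C)C=C[C@H]1OC(C)(C)O2
F3 | step 11 | C1' carbinol from F2 and 15 (both C1' epimers) | CCCCCCCC/C=C\CCCCCCC(O)[C@]12C[C@H](O[Si](c3ccccc3)(c3ccccc3)C(C)(C)C)C=C[C@H]1OC(C)(C)O2
F4 | step 11 | S-methyl xanthate of F3 | CCCCCCCC/C=C\CCCCCCC(OC(=S)SC)[C@]12C[C@H](O[Si](c3ccccc3)(c3ccccc3)C(C)(C)C)C=C[C@H]1OC(C)(C)O2
F5 | step 14 | triol (17 without the acetonide) | CCCCCCCC/C=C\CCCCCCC[C@]1(O)C[C@H](O)C=C[C@H]1O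
F6 | step 14 | C4/C5 cyclic phenylboronate of F5 | CCCCCCCC/C=C\CCCCCCC[C@]12C[C@H](O)C=C[C@H]1OB(c3ccccc3)O2
F7 | step 14 | enone C4/C5 phenylboronate | CCCCCCCC/C=C\CCCCCCC[C@]12CC(=O)C=C[C@H]1OB(c3ccccc3)O2
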